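**Retrosynthetic overview**
1. Ebenfuran III ⇐ BCl3 dealkylation of the fully O-alkylated 2-aryl-benzofuran-3-carbaldehyde (two i-Pr ethers, plus the 4-OMe, which the peri-CHO singles out).
2. The furan ring is the only ring formed (both benzene rings are bought): the O1–C2 bond is closed by phenol→ketone cyclodehydration in a new acid cascade from a trans-epoxychalcone, whose 1,2-aroyl shift first puts ring A on the formyl-bearing carbon.
3. Epoxychalcone ⇐ Claisen–Schmidt condensation/Weitz–Scheffer epoxidation of a MOM-protected salicylaldehyde (ring A) with 2,4-diisopropoxyacetophenone (ring B).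
4. Ring-A aldehyde ⇐ mirror-symmetric 3,5-dimethoxy-4-prenylphenol ⇐ 3,5-dimethoxyphenol (metalation/prenylation between the two OMe groups); the symmetry removes every regiochemical choice on ring A.

Assumption: the target has no stereocentre and its prenyl alkene carries two identical methyl groups, so it is achiral and "single enantiomer" needs no action; the only stereo-defined intermediates are the E-chalcone and the racemic trans-epoxide, both erased in step 7.

**Step 1**
Reactants: 1 3,5-dimethoxyphenol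
Product: 2 (3,5-dimethoxyphenoxy)tri(propan-2-yl)silane
Conditions: TIPSCl (1.1 eq), imidazole (2 eq), DMF, rt
Reagents that add atoms: chlorotri(propan-2-yl)silane (TIPSCl), CC(C)[Si](Cl)(C(C)C)C(C)C
Why: Standard imidazole-promoted O-silylation; the bulky, weakly coordinating OTIPS group removes the acidic proton and shields both positions next to it, so the next metalation can only go between the two methoxy groups.

**Step 2**
Reactants: 2 (3,5-dimethoxyphenoxy)tri(propan-2-yl)silane
Product: 5 3,5-dimethoxy-4-(3-methylbut-2-en-1-yl)phenol, via aryllithium 3 (not isolated), via prenylated silyl ether 4 (not isolated)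
Conditions: n-BuLi (1.2 eq), THF, 0 °C → rt; CuI (10 mol%), prenyl bromide, −78 °C → rt; then TBAF (1.5 eq), rt
Reagents that add atoms: 1-bromo-3-methylbut-2-ene (prenyl bromide), CC(C)=CCBr
Why: Directed ortho-metalation at the carbon flanked by two OMe groups (as in 1,3-dimethoxybenzene), SN2 allylation of the aryl metal and fluoride desilylation in the same flask give a mirror-symmetric phenol whose two free ring positions are equivalent.

**Step 3**
Reactants: 5 3,5-dimethoxy-4-(3-methylbut-2-en-1-yl)phenol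
Product: 6 6-hydroxy-2,4-dimethoxy-3-(3-methylbut-2-en-1-yl)benzaldehyde
Conditions: MgCl2 (2 eq), Et3N (4 eq), (CH2O)n (6 eq), MeCN, reflux; cold 1 M HCl work-up
Reagents that add atoms: paraformaldehyde (formaldehyde), C=O
Why: Magnesium-phenoxide-directed ortho-formylation (Casnati–Skattebøl); para is blocked and the two ortho positions are equivalent, so one salicylaldehyde forms and the prenyl group meets neither strong acid nor oxidant.

**Step 4**
Reactants: 6 6-hydroxy-2,4-dimethoxy-3-(3-methylbut-2-en-1-yl)benzaldehyde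
Product: 7 2,4-dimethoxy-6-(methoxymethoxy)-3-(3-methylbut-2-en-1-yl)benzaldehyde
Conditions: MOMCl (1.5 eq), K2CO3 (3 eq), acetone, 50 °C
Reagents that add atoms: chloromethyl methyl ether (MOMCl), COCCl
Why: Williamson-type O-alkylation (MOM protection); the acetal survives the basic condensation/epoxidation and is the only group that the acid step must later remove from ring A.

**Step 5**
Reactants: 8 1-(2,4-dihydroxyphenyl)ethan-1-one
Product: 9 1-[2,4-di(propan-2-yloxy)phenyl]ethan-1-one
Conditions: 2-bromopropane (5 eq), K2CO3 (4 eq), KI (cat.), DMF, 80 °C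
Reagents that add atoms: 2-bromopropane, CC(C)Br
Why: Williamson etherification; isopropyl ethers resist base, peroxide and Brønsted acid, stop the 2'-oxygen from closing an isoflavone ring in step 7, and leave with BCl3 at the end.

**Step 6**
Reactants: 7 2,4-dimethoxy-6-(methoxymethoxy)-3-(3-methylbut-2-en-1-yl)benzaldehyde; 9 1-[2,4-di(propan-2-yloxy)phenyl]ethan-1-one
Product: 11 rac-trans-[3-[2,4-dimethoxy-6-(methoxymethoxy)-3-(3-methylbut-2-en-1-yl)phenyl]oxiran-2-yl][2,4-di(propan-2-yloxy)phenyl]methanone, via chalcone 10 (not isolated)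
Conditions: KOH (4 eq), EtOH/THF, rt, 36 h; then 30% H2O2 (4 eq), 0 °C → rt; extractive work-up, used crude at once
Reagents that add atoms: hydrogen peroxide, OO
Why: Claisen–Schmidt aldol condensation gives the E-enone and Weitz–Scheffer nucleophilic epoxidation (HOO− adds only to the electron-poor enone, not to the prenyl alkene) gives the trans-epoxide as a racemate through the rotatable β-peroxy enolate; both stereocentres are erased in step 7.

**Step 7**
Reactants: 11 rac-trans-[3-[2,4-dimethoxy-6-(methoxymethoxy)-3-(3-methylbut-2-en-1-yl)phenyl]oxiran-2-yl][2,4-di(propan-2-yloxy)phenyl]methanone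
Product: 14 2-[2,4-di(propan-2-yloxy)phenyl]-4,6-dimethoxy-5-(3-methylbut-2-en-1-yl)-1-benzofuran-3-carbaldehyde, via formyl ketone 12 (not isolated), via phenolic formyl ketone 13 (not isolated)
Conditions: BF3·OEt2 (0.3 eq), CH2Cl2, −40 °C, 20 min; then TsOH·H2O (0.5 eq), HFIP, 0 °C → rt
Reagents that add atoms: none
Why: Proposed new method: a one-flask epoxychalcone → 2-aryl-3-formylbenzofuran ring transposition in which BF3 opens the oxirane at the benzylic carbon (cation stabilised by the 2,4,6-trioxygenated ring) and the aroyl group makes a 1,2-shift (House–Meinwald/semipinacol) to give 12, then TsOH/HFIP cleaves the aryl MOM acetal and the freed phenol adds 5-exo-trig to the ketone, the hemiketal ionising to an oxocarbenium ion stabilised by the 2,4-dialkoxyphenyl ring and losing the acidic C3–H so that the new C–O bond ends at C2 and CHO stays at C3 (closure on CHO would need a far less stabilised secondary oxocarbenium ion); the closest known reactions are the Lewis-acid rearrangement of chalcone oxides to formyl-deoxybenzoins used in isoflavone synthesis and the strong-acid/HFIP conversion of 2-alkoxy-3-acyl-2,3-dihydrobenzofurans into 3-formylbenzofurans, and what is new is their merger on an epoxide whose ortho-oxygen sits on the β-aryl ring; no stereocentre is set.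

**Step 8**
Reactants: 14 2-[2,4-di(propan-2-yloxy)phenyl]-4,6-dimethoxy-5-(3-methylbut-2-en-1-yl)-1-benzofuran-3-carbaldehyde
Product: 15 2-(2,4-dihydroxyphenyl)-4-hydroxy-6-methoxy-5-(3-methylbut-2-en-1-yl)-1-benzofuran-3-carbaldehyde
Conditions: BCl3 (6 eq, 1 M in CH2Cl2), CH2Cl2, −78 → 0 °C; poured into cold aq NaHCO3
Reagents that add atoms: none
Why: Lewis-acid ether dealkylation with BCl3 removes the two secondary isopropyl ethers and the one methyl ether that is chelated to the C3 formyl group and twisted out of plane by its two ortho neighbours, while the unchelated 6-OMe survives at ≤0 °C; the substrate has no free OH, so no protic acid meets the prenyl group before the cold basic quench.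

**Compound list**
1 | 3,5-dimethoxyphenol | COc1cc(O)cc(OC)c1 | starting material
2 | (3,5-dimethoxyphenoxy)tri(propan-2-yl)silane | COc1cc(O[Si](C(C)C)(C(C)C)C(C)C)cc(OC)c1 | intermediate
3 | [2,6-dimethoxy-4-(triisopropylsilyloxy)phenyl]lithium | [Li]c1c(OC)cc(O[Si](C(C)C)(C(C)C)C(C)C)cc1OC | intermediate
4 | [3,5-dimethoxy-4-(3-methylbut-2-en-1-yl)phenoxy]tri(propan-2-yl)silane | COc1cc(O[Si](C(C)C)(C(C)C)C(C)C)cc(OC)c1CC=C(C)C | intermediate
5 | 3,5-dimethoxy-4-(3-methylbut-2-en-1-yl)phenol | COc1cc(O)cc(OC)c1CC=C(C)C | intermediate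
6 | 6-hydroxy-2,4-dimethoxy-3-(3-methylbut-2-en-1-yl)benzaldehyde | COc1cc(O)c(C=O)c(OC)c1CC=C(C)C | intermediate
7 | 2,4-dimethoxy-6-(methoxymethoxy)-3-(3-methylbut-2-en-1-yl)benzaldehyde | COCOc1cc(OC)c(CC=C(C)C)c(OC)c1C=O | intermediate
8 | 1-(2,4-dihydroxyphenyl)ethan-1-one | CC(=O)c1ccc(O)cc1O | starting material
9 | 1-[2,4-di(propan-2-yloxy)phenyl]ethan-1-one | CC(=O)c1ccc(OC(C)C)cc1OC(C)C | intermediate
10 | (E)-1-[2,4-di(propan-2-yloxy)phenyl]-3-[2,4-dimethoxy-6-(methoxymethoxy)-3-(3-methylbut-2-en-1-yl)phenyl]prop-2-en-1-one | COCOc1cc(OC)c(CC=C(C)C)c(OC)c1/C=C/C(=O)c1ccc(OC(C)C)cc1OC(C)C | intermediate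
11 | rac-trans-[3-[2,4-dimethoxy-6-(methoxymethoxy)-3-(3-methylbut-2-en-1-yl)phenyl]oxiran-2-yl][2,4-di(propan-2-yloxy)phenyl]methanone (racemate; one enantiomer drawn) | O=C(c1ccc(OC(C)C)cc1OC(C)C)[C@H]1O[C@@H]1c1c(OCOC)cc(OC)c(CC=C(C)C)c1OC | intermediate
12 | 3-[2,4-di(propan-2-yloxy)phenyl]-2-[2,4-dimethoxy-6-(methoxymethoxy)-3-(3-methylbut-2-en-1-yl)phenyl]-3-oxopropanal (racemic, enolisable) | O=CC(C(=O)c1ccc(OC(C)C)cc1OC(C)C)c1c(OCOC)cc(OC)c(CC=C(C)C)c1OC | intermediate
13 | 3-[2,4-di(propan-2-yloxy)phenyl]-2-[6-hydroxy-2,4-dimethoxy-3-(3-methylbut-2-en-1-yl)phenyl]-3-oxopropanal (racemic, enolisable) | O=CC(C(=O)c1ccc(OC(C)C)cc1OC(C)C)c1c(O)cc(OC)c(CC=C(C)C)c1OC | intermediate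
14 | 2-[2,4-di(propan-2-yloxy)phenyl]-4,6-dimethoxy-5-(3-methylbut-2-en-1-yl)-1-benzofuran-3-carbaldehyde | COc1cc2oc(-c3ccc(OC(C)C)cc3OC(C)C)c(C=O)c2c(OC)c1CC=C(C)C | intermediate
15 | 2-(2,4-dihydroxyphenyl)-4-hydroxy-6-methoxy-5-(3-methylbut-2-en-1-yl)-1-benzofuran-3-carbaldehyde (ebenfuran III) | COc1cc2oc(-c3ccc(O)cc3O)c(C=O)c2c(O)c1CC=C(C)C | target

**Step count and risks**
Total steps: 8. Longest linear sequence: 7 (steps 1, 2, 3, 4, 6, 7, 8); step 5 is the one-step side branch.

Step 7 (proposed new cascade) is the most likely to fail. The benzylic cation could instead undergo a hydride shift to the 1,2-diketone or be trapped by the MOM oxygen, the phenol could close on CHO to give the 3-aroylbenzofuran, and HFIP/TsOH could attack the prenyl alkene. The fallback uses only known reaction types, sets out from 5 and 9 and comes back at 14. Phenol 5 is iodinated with NIS (CH2Cl2, −40 °C; the two ortho positions are equivalent) to 2-iodo-3,5-dimethoxy-4-(3-methylbut-2-en-1-yl)phenol F1. Ketone 9 is converted by Vilsmeier–Haack–Arnold chloroformylation (POCl3, DMF, 60 °C) into (2Z)-3-chloro-3-[2,4-di(propan-2-yloxy)phenyl]prop-2-enal F2. Addition–elimination of the phenoxide of F1 on F2 (K2CO3, DMF, 40 °C) makes the O1–C2 bond first and gives 3-[2,4-di(propan-2-yloxy)phenyl]-3-[2-iodo-3,5-dimethoxy-4-(3-methylbut-2-en-1-yl)phenoxy]prop-2-enal F3. An intramolecular Heck cyclisation (Pd(OAc)2, PPh3, K2CO3, DMF, 90 °C) then closes C3–C3a and delivers 14.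

Step 8 is the second risk. The prenyl group may not tolerate BCl3 and the isopropyl cations it releases, and the chelate that singles out the 4-OMe is seven-membered. The fallback replaces the Lewis-acid end game by two orthogonal mild steps; it sets out from 8 and comes back at 15. Ketone 8 is allylated (allyl bromide, K2CO3, DMF) to 1-[2,4-bis(prop-2-en-1-yloxy)phenyl]ethan-1-one F4. Under the conditions of step 6 with 7 this gives, through (E)-1-[2,4-bis(prop-2-en-1-yloxy)phenyl]-3-[2,4-dimethoxy-6-(methoxymethoxy)-3-(3-methylbut-2-en-1-yl)phenyl]prop-2-en-1-one F5 in the flask, rac-trans-[2,4-bis(prop-2-en-1-yloxy)phenyl][3-[2,4-dimethoxy-6-(methoxymethoxy)-3-(3-methylbut-2-en-1-yl)phenyl]oxiran-2-yl]methanone F6. The conditions of step 7 carry F6 through 3-[2,4-bis(prop-2-en-1-yloxy)phenyl]-2-[2,4-dimethoxy-6-(methoxymethoxy)-3-(3-methylbut-2-en-1-yl)phenyl]-3-oxopropanal F7 and 3-[2,4-bis(prop-2-en-1-yloxy)phenyl]-2-[6-hydroxy-2,4-dimethoxy-3-(3-methylbut-2-en-1-yl)phenyl]-3-oxopropanal F8 (both in the flask) to 2-[2,4-bis(prop-2-en-1-yloxy)phenyl]-4,6-dimethoxy-5-(3-methylbut-2-en-1-yl)-1-benzofuran-3-carbaldehyde F9. MgI2·OEt2 (toluene/THF, 60 °C) removes only the methyl group held in the Mg chelate with the formyl oxygen, by iodide SN2 and without protic acid, a method known to spare a prenyl group next to the freed OH; this gives 2-[2,4-bis(prop-2-en-1-yloxy)phenyl]-4-hydroxy-6-methoxy-5-(3-methylbut-2-en-1-yl)-1-benzofuran-3-carbaldehyde F10. Pd(0) deallylation (Pd(PPh3)4, K2CO3, MeOH, rt) then gives 15.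

Step 6 is the third risk. The electron-rich, doubly ortho-substituted aldehyde 7 condenses slowly, left-over aldehyde can suffer Dakin oxidation when H2O2 is added, and the very electron-rich epoxide is labile. The fallback builds the epoxide without any oxidant; it sets out from 9 and 7 and comes back at 11. Ketone 9 is α-brominated (CuBr2, EtOAc/CHCl3, reflux) to 2-bromo-1-[2,4-di(propan-2-yloxy)phenyl]ethan-1-one F11. A Darzens condensation of F11 with 7 (t-BuOK, THF, −20 °C → rt) forms the C–C bond and the trans-oxirane of 11 in one operation.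

**Further compounds**
F1 | step 7 | 2-iodo-3,5-dimethoxy-4-(3-methylbut-2-en-1-yl)phenol | COc1cc(O)c(I)c(OC)c1CC=C(C)C
F2 | step 7 | (2Z)-3-chloro-3-[2,4-di(propan-2-yloxy)phenyl]prop-2-enal | O=C/C=C(\Cl)c1ccc(OC(C)C)cc1OC(C)C
F3 | step 7 | 3-[2,4-di(propan-2-yloxy)phenyl]-3-[2-iodo-3,5-dimethoxy-4-(3-methylbut-2-en-1-yl)phenoxy]prop-2-enal (E/Z mixture) | O=CC=C(Oc1cc(OC)c(CC=C(C)C)c(OC)c1I)c1ccc(OC(C)C)cc1OC(C)C
F4 | step 8 | 1-[2,4-bis(prop-2-en-1-yloxy)phenyl]ethan-1-one | CC(=O)c1ccc(OCC=C)cc1OCC=C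
F5 | step 8 | (E)-1-[2,4-bis(prop-2-en-1-yloxy)phenyl]-3-[2,4-dimethoxy-6-(methoxymethoxy)-3-(3-methylbut-2-en-1-yl)phenyl]prop-2-en-1-one | COCOc1cc(OC)c(CC=C(C)C)c(OC)c1/C=C/C(=O)c1ccc(OCC=C)cc1OCC=C
F6 | step 8 | rac-trans-[2,4-bis(prop-2-en-1-yloxy)phenyl][3-[2,4-dimethoxy-6-(methoxymethoxy)-3-(3-methylbut-2-en-1-yl)phenyl]oxiran-2-yl]methanone (racemate; one enantiomer drawn) | O=C(c1ccc(OCC=C)cc1OCC=C)[C@H]1O[C@@H]1c1c(OCOC)cc(OC)c(CC=C(C)C)c1OC
F7 | step 8 | 3-[2,4-bis(prop-2-en-1-yloxy)phenyl]-2-[2,4-dimethoxy-6-(methoxymethoxy)-3-(3-methylbut-2-en-1-yl)phenyl]-3-oxopropanal (racemic, enolisable) | O=CC(C(=O)c1ccc(OCC=C)cc1OCC=C)c1c(OCOC)cc(OC)c(CC=C(C)C)c1OC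
F8 | step 8 | 3-[2,4-bis(prop-2-en-1-yloxy)phenyl]-2-[6-hydroxy-2,4-dimethoxy-3-(3-methylbut-2-en-1-yl)phenyl]-3-oxopropanal (racemic, enolisable) | O=CC(C(=O)c1ccc(OCC=C)cc1OCC=C)c1c(O)cc(OC)c(CC=C(C)C)c1OC
F9 | step 8 | 2-[2,4-bis(prop-2-en-1-yloxy)phenyl]-4,6-dimethoxy-5-(3-methylbut-2-en-1-yl)-1-benzofuran-3-carbaldehyde | COc1cc2oc(-c3ccc(OCC=C)cc3OCC=C)c(C=O)c2c(OC)c1CC=C(C)C
F10 | step 8 | 2-[2,4-bis(prop-2-en-1-yloxy)phenyl]-4-hydroxy-6-methoxy-5-(3-methylbut-2-en-1-yl)-1-benzofuran-3-carbaldehyde | COc1cc2oc(-c3ccc(OCC=C)cc3OCC=C)c(C=O)c2c(O)c1CC=C(C)C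
F11 | step 6 | 2-bromo-1-[2,4-di(propan-2-yloxy)phenyl]ethan-1-one | O=C(CBr)c1ccc(OC(C)C)cc1OC(C)C
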